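**Retrosynthetic overview**

1. Feature: in the lactone ring (O1, C2 bearing CO2Me, C3 bearing the catechol, C4, C5 = carbonyl) the aryl-bearing C3 is a benzylic methine directly beside the carbinol carbon C2. The C3–C4 ring bond is therefore cut as a 1,5 C–H insertion of a C4 carbene tethered through C5 and O1.
2. Late disconnections: the four MOM ethers, then the exocyclic C–aryl bond of the (Z)-benzylidene (Suzuki coupling of a (Z)-enol triflate obtained by formylating C4 of the saturated cis lactone).
3. Key disconnection: C3–C4, by rhodium-carbenoid insertion of the diazoacetate of methyl (S)-3-aryl-lactate into a benzylic C–H. This closes the only ring of the target and sets C3.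
4. The lactate comes from methyl (S)-glycidate (source of the C2 stereocentre) and an aryl Grignard reagent; both aryl groups derive from one MOM-protected 4-bromocatechol.

Key step: step 6

Remark (assumption): the catalyst hand in step 6 is assigned from the sense of induction this ligand family is expected to show with unsubstituted 2-arylethyl diazoacetates; should the first run show the opposite sense, Rh2(4S-MPPIM)4 replaces it with nothing else changed.

**Route**

Step 1
Reactants: 1 4-bromobenzene-1,2-diol (4-bromocatechol)
Product: 2 4-bromo-1,2-bis(methoxymethoxy)benzene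
Conditions: MOMCl, iPr2NEt, CH2Cl2, 0 °C to rt
Reagents that add atoms: chloromethyl methyl ether (MOMCl), COCCl
Why: Williamson-type O-alkylation of both phenols by the reactive α-chloro ether; the MOM acetals should withstand the Grignard, carbenoid, base and palladium steps and are removed by acid at the end.

Step 2
Reactants: 2 4-bromo-1,2-bis(methoxymethoxy)benzene
Product: 3 2-[3,4-bis(methoxymethoxy)phenyl]-4,4,5,5-tetramethyl-1,3,2-dioxaborolane
Conditions: B2pin2, Pd(dppf)Cl2 (3 mol%), KOAc, 1,4-dioxane, 85 °C
Reagents that add atoms: bis(pinacolato)diboron, CC1(C)OB(OC1(C)C)B1OC(C)(C)C(C)(C)O1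
Why: Miyaura borylation, in which zerovalent palladium inserts into the C–Br bond and the acetate-activated diboron transmetalates; KOAc is too weak a base to start Suzuki homocoupling and the MOM ethers are inert.

Step 3
Reactants: 2 4-bromo-1,2-bis(methoxymethoxy)benzene; 4 methyl (2S)-oxirane-2-carboxylate (methyl (S)-glycidate)
Product: 6 methyl (2S)-3-[3,4-bis(methoxymethoxy)phenyl]-2-hydroxypropanoate, via arylmagnesium bromide 5 (not isolated)
Conditions: Mg, THF, 45 °C; then 4, CuBr·SMe2 (10 mol%), THF, −40 °C; aq. NH4Cl
Reagents that add atoms: none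
Why: Copper-catalysed Grignard opening of a terminal epoxide, an SN2 attack of the arylcopper species at the unsubstituted CH2 of the glycidate that outruns addition to the ester at low temperature; no bond to C2 is broken, so the (S) centre is that of the glycidate.

Step 4
Reactants: 6 methyl (2S)-3-[3,4-bis(methoxymethoxy)phenyl]-2-hydroxypropanoate; 7 bromoacetyl bromide
Product: 8 methyl (2S)-3-[3,4-bis(methoxymethoxy)phenyl]-2-(2-bromoacetoxy)propanoate
Conditions: NaHCO3, MeCN, 0 °C
Reagents that add atoms: none
Why: O-acylation of the secondary alcohol by the acid bromide, with bicarbonate taking up HBr so that the MOM acetals and the C2 centre are not exposed to acid or strong base.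

Step 5
Reactants: 8 methyl (2S)-3-[3,4-bis(methoxymethoxy)phenyl]-2-(2-bromoacetoxy)propanoate
Product: 10 methyl (2S)-3-[3,4-bis(methoxymethoxy)phenyl]-2-(2-diazoacetoxy)propanoate, via N-alkylated ditosylhydrazine 9 (not isolated)
Conditions: TsNHNHTs, DBU, THF, 0 °C
Reagents that add atoms: N,N'-ditosylhydrazine, Cc1ccc(cc1)S(=O)(=O)NNS(=O)(=O)c1ccc(C)cc1
Why: Fukuyama diazoacetate synthesis, in which the bromoacetate alkylates the ditosylhydrazine anion and DBU then expels two sulfinate ions to leave the diazo group; the short, cold exposure to DBU should leave the α-acyloxy ester centre intact.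

Step 6
Reactants: 10 methyl (2S)-3-[3,4-bis(methoxymethoxy)phenyl]-2-(2-diazoacetoxy)propanoate
Product: 11 methyl (2S,3S)-3-[3,4-bis(methoxymethoxy)phenyl]-5-oxotetrahydrofuran-2-carboxylate (aryl and ester cis)
Conditions: Rh2(4R-MPPIM)4 (dirhodium tetrakis[methyl (4R)-2-oxo-1-(3-phenylpropanoyl)imidazolidine-4-carboxylate], 1 mol%), CH2Cl2, 40 °C, slow addition of 10
Reagents that add atoms: none
Why: This is a rhodium-carbenoid intramolecular C–H insertion: the divalent rhodium carboxamidate expels N2 from 10 to give an electrophilic carbenoid, which inserts through a concerted, hydride-transfer-like three-centre transition state into one benzylic C–H with retention at carbon, forming the C3–C4 bond. The closest known reaction is the enantioselective benzylic insertion of 2-arylethyl diazoacetates to 4-aryl-γ-butyrolactones on the same carboxamidate catalysts. The lactone ring closes as a 1,5-insertion through a five-membered transition state, the tether being the ester linkage C5–O1. The new C3 stereocentre is fixed by which of the two diastereotopic benzylic hydrogens is taken, and this is decided by the chiral ligand pocket; the (4R) catalyst is chosen because the (4S) antipode is expected to give the opposite configuration at the aryl carbon, while C2 (S) is a spectator and is retained. Chemoselectivity is needed over aromatic cycloaddition, carbene dimerisation and insertion at C2–H: the dialkoxyaryl group activates the benzylic hydrogens, the two acyl groups on C2 deactivate its C–H (whose insertion would also give a strained four-membered ring), the carboxamidate ligands moderate the carbenoid and slow addition keeps the diazo concentration low. The cis sense beside an ester-bearing carbinol carbon is untested and rests on catalyst control overriding a likely substrate preference for the trans ring.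

Step 7
Reactants: 11 methyl (2S,3S)-3-[3,4-bis(methoxymethoxy)phenyl]-5-oxotetrahydrofuran-2-carboxylate; 12 tert-butoxybis(dimethylamino)methane
Product: 13 methyl (2S,3R,4E)-3-[3,4-bis(methoxymethoxy)phenyl]-4-[(dimethylamino)methylidene]-5-oxotetrahydrofuran-2-carboxylate (drawn E; either geometry converges in step 8)
Conditions: t-BuOCH(NMe2)2, PhMe, 60 °C
Reagents that add atoms: none
Why: Bredereck aminomethylenation, a condensation of the aminal ester with the most acidic C–H (the lactone α-CH2 at C4) driven by loss of tert-butanol and dimethylamine; it needs no stoichiometric strong base, and the lactone CH2 is more acidic than the C2–H of the acyclic ester, which should limit epimerisation at C2 (the C3 descriptor changes to R only through the priority rules).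

Step 8
Reactants: 13 methyl (2S,3R,4E)-3-[3,4-bis(methoxymethoxy)phenyl]-4-[(dimethylamino)methylidene]-5-oxotetrahydrofuran-2-carboxylate
Product: 14 methyl (2S,3R,4Z)-3-[3,4-bis(methoxymethoxy)phenyl]-4-(hydroxymethylidene)-5-oxotetrahydrofuran-2-carboxylate (enol tautomer of the 4-formyl lactone)
Conditions: 1 M aq. HCl, THF, 0 °C
Reagents that add atoms: water, O
Why: Hydrolysis of a vinylogous carbamate (C-protonation, addition of water to the iminium ion, loss of dimethylamine) to the hydrogen-bonded hydroxymethylene lactone; brief contact with cold dilute acid should spare the MOM acetals.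

Step 9
Reactants: 14 methyl (2S,3R,4Z)-3-[3,4-bis(methoxymethoxy)phenyl]-4-(hydroxymethylidene)-5-oxotetrahydrofuran-2-carboxylate
Product: 15 methyl (2S,3R,4Z)-3-[3,4-bis(methoxymethoxy)phenyl]-5-oxo-4-{[(trifluoromethanesulfonyl)oxy]methylidene}tetrahydrofuran-2-carboxylate
Conditions: LiOTf, Et3N, CH2Cl2, 0 °C; then Tf2O, −78 to 0 °C
Reagents that add atoms: trifluoromethanesulfonic anhydride, O=S(=O)(OS(=O)(=O)C(F)(F)F)C(F)(F)F
Why: Chelation-controlled enol triflate formation (O-sulfonylation of a 1,3-dicarbonyl enolate): lithium bridges the enolate oxygen and the lactone carbonyl, so the oxygen is held on the C5 side and is triflated there to give the Z geometry, which the C3 aryl group should also favour by crowding the other side.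

Step 10
Reactants: 15 methyl (2S,3R,4Z)-3-[3,4-bis(methoxymethoxy)phenyl]-5-oxo-4-{[(trifluoromethanesulfonyl)oxy]methylidene}tetrahydrofuran-2-carboxylate; 3 2-[3,4-bis(methoxymethoxy)phenyl]-4,4,5,5-tetramethyl-1,3,2-dioxaborolane
Product: 16 methyl (2S,3R,4Z)-4-[3,4-bis(methoxymethoxy)benzylidene]-3-[3,4-bis(methoxymethoxy)phenyl]-5-oxotetrahydrofuran-2-carboxylate
Conditions: Pd(dppf)Cl2 (5 mol%), K3PO4, THF–H2O, rt to 40 °C
Reagents that add atoms: none
Why: Suzuki–Miyaura coupling, in which oxidative addition of zerovalent palladium to the electron-poor enol triflate and the reductive elimination both retain the alkene geometry, so the aryl group takes the place of the triflate on the C5 side (Z); the mild phosphate base and low temperature are chosen to spare the C2 centre.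

Step 11
Reactants: 16 methyl (2S,3R,4Z)-4-[3,4-bis(methoxymethoxy)benzylidene]-3-[3,4-bis(methoxymethoxy)phenyl]-5-oxotetrahydrofuran-2-carboxylate
Product: 17 methyl (2S,3R,4Z)-4-(3,4-dihydroxybenzylidene)-3-(3,4-dihydroxyphenyl)-5-oxotetrahydrofuran-2-carboxylate (target)
Conditions: HCl (about 2 M) in MeOH, 0 °C to rt, argon, dark
Reagents that add atoms: none
Why: Acid-catalysed acetal exchange releases the four phenols and passes the methylene units to methanol; methanol makes any exchange at the methyl ester degenerate, the γ-lactone should reclose if opened, and the non-basic medium leaves C2, C3 and the Z alkene untouched, with light and oxygen excluded to protect the alkene and the catechols.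

**Compound list**

1 | 4-bromobenzene-1,2-diol | Oc1ccc(Br)cc1O | starting material
2 | 4-bromo-1,2-bis(methoxymethoxy)benzene | COCOc1ccc(Br)cc1OCOC | intermediate
3 | 2-[3,4-bis(methoxymethoxy)phenyl]-4,4,5,5-tetramethyl-1,3,2-dioxaborolane | COCOc1ccc(cc1OCOC)B1OC(C)(C)C(C)(C)O1 | intermediate
4 | methyl (2S)-oxirane-2-carboxylate | COC(=O)[C@@H]1CO1 | starting material
5 | [3,4-bis(methoxymethoxy)phenyl]magnesium bromide | COCOc1ccc([Mg]Br)cc1OCOC | intermediate (not isolated)
6 | methyl (2S)-3-[3,4-bis(methoxymethoxy)phenyl]-2-hydroxypropanoate | COC(=O)[C@@H](O)Cc1ccc(OCOC)c(OCOC)c1 | intermediate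
7 | bromoacetyl bromide | BrCC(=O)Br | starting material
8 | methyl (2S)-3-[3,4-bis(methoxymethoxy)phenyl]-2-(2-bromoacetoxy)propanoate | COC(=O)[C@@H](OC(=O)CBr)Cc1ccc(OCOC)c(OCOC)c1 | intermediate
9 | methyl (2S)-3-[3,4-bis(methoxymethoxy)phenyl]-2-{2-[1,2-bis(4-methylbenzenesulfonyl)hydrazin-1-yl]acetoxy}propanoate | COC(=O)[C@@H](OC(=O)CN(NS(=O)(=O)c1ccc(C)cc1)S(=O)(=O)c1ccc(C)cc1)Cc1ccc(OCOC)c(OCOC)c1 | intermediate (not isolated)
10 | methyl (2S)-3-[3,4-bis(methoxymethoxy)phenyl]-2-(2-diazoacetoxy)propanoate | COC(=O)[C@@H](OC(=O)C=[N+]=[N-])Cc1ccc(OCOC)c(OCOC)c1 | intermediate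
11 | methyl (2S,3S)-3-[3,4-bis(methoxymethoxy)phenyl]-5-oxotetrahydrofuran-2-carboxylate | COC(=O)[C@H]1OC(=O)C[C@H]1c1ccc(OCOC)c(OCOC)c1 | intermediate
12 | tert-butoxybis(dimethylamino)methane | CC(C)(C)OC(N(C)C)N(C)C | starting material
13 | methyl (2S,3R,4E)-3-[3,4-bis(methoxymethoxy)phenyl]-4-[(dimethylamino)methylidene]-5-oxotetrahydrofuran-2-carboxylate | COC(=O)[C@H]1OC(=O)/C(=C/N(C)C)[C@H]1c1ccc(OCOC)c(OCOC)c1 | intermediate
14 | methyl (2S,3R,4Z)-3-[3,4-bis(methoxymethoxy)phenyl]-4-(hydroxymethylidene)-5-oxotetrahydrofuran-2-carboxylate | COC(=O)[C@H]1OC(=O)/C(=C\O)[C@H]1c1ccc(OCOC)c(OCOC)c1 | intermediate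
15 | methyl (2S,3R,4Z)-3-[3,4-bis(methoxymethoxy)phenyl]-5-oxo-4-{[(trifluoromethanesulfonyl)oxy]methylidene}tetrahydrofuran-2-carboxylate | COC(=O)[C@H]1OC(=O)/C(=C\OS(=O)(=O)C(F)(F)F)[C@H]1c1ccc(OCOC)c(OCOC)c1 | intermediate
16 | methyl (2S,3R,4Z)-4-[3,4-bis(methoxymethoxy)benzylidene]-3-[3,4-bis(methoxymethoxy)phenyl]-5-oxotetrahydrofuran-2-carboxylate | COC(=O)[C@H]1OC(=O)/C(=C\c2ccc(OCOC)c(OCOC)c2)[C@H]1c1ccc(OCOC)c(OCOC)c1 | intermediate
17 | methyl (2S,3R,4Z)-4-(3,4-dihydroxybenzylidene)-3-(3,4-dihydroxyphenyl)-5-oxotetrahydrofuran-2-carboxylate | COC(=O)[C@H]1OC(=O)/C(=C\c2ccc(O)c(O)c2)[C@H]1c1ccc(O)c(O)c1 | target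

**Step count**

Total: 11 steps. Longest linear sequence: 10 steps (1 → 2 → 6 → 8 → 10 → 11 → 13 → 14 → 15 → 16 → 17; steps 1 and 3 to 11).

**Steps most likely to fail**

Step 6. The carbenoid may take the other diastereotopic benzylic hydrogen, because the trans ring is the less crowded one and may override the catalyst, so that the C3 epimer dominates. The fallback sets out from 10 and returns at 11, and it resets C3 by hydrogenation instead of by the insertion. Compound 10 is cyclised without regard to the C3 outcome (same conditions, or the achiral dirhodium tetracaprolactamate Rh2(cap)4) to a lactone in which the trans isomer methyl (2S,3R)-3-[3,4-bis(methoxymethoxy)phenyl]-5-oxotetrahydrofuran-2-carboxylate F1 may prevail. LDA in THF at −78 °C followed by PhSeCl should give the 4-(phenylselanyl) lactone F2. H2O2 and pyridine in CH2Cl2 at 0 °C (selenoxide syn-elimination, kept free of base to protect C2) should give the butenolide methyl (2S)-3-[3,4-bis(methoxymethoxy)phenyl]-5-oxo-2,5-dihydrofuran-2-carboxylate F3, in which C3 is no longer a stereocentre. Hydrogenation (H2, Pd/C, EtOAc) should deliver hydrogen to the ring face away from the C2 ester, which places the aryl group on the ester side and gives the cis lactone 11.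

Step 7. Traces of tert-butoxide and the liberated dimethylamine at 60 °C may epimerise C2 (the cis ester turning trans) or attack the methyl ester. The fallback sets out from 11 and returns at 14, bypassing 13, by a kinetic Claisen formylation: LiHMDS in THF at −78 °C deprotonates the lactone CH2, 2,2,2-trifluoroethyl formate is added at −78 °C, and the mixture is quenched cold with acetic acid. The enolate of the formyl lactone forms at once and is no longer basic enough to touch C2. This fallback makes no new compound (F0).

Step 10. Aqueous base may cleave the activated enol triflate at sulfur back to 14, epimerise C2, or move the exocyclic double bond into the ring. The fallback sets out from 15 and from 5 (made from 2 as in step 3) and returns at 16 by a base-free Negishi coupling: 5 is transmetalated with ZnCl2 in THF to [3,4-bis(methoxymethoxy)phenyl]zinc chloride F4, which should couple with 15 under Pd(PPh3)4 in THF at rt with retention of the Z geometry.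

**Further compounds**

F1 | step 6 | methyl (2S,3R)-3-[3,4-bis(methoxymethoxy)phenyl]-5-oxotetrahydrofuran-2-carboxylate (aryl trans to ester) | COC(=O)[C@H]1OC(=O)C[C@@H]1c1ccc(OCOC)c(OCOC)c1
F2 | step 6 | methyl (2S)-3-[3,4-bis(methoxymethoxy)phenyl]-5-oxo-4-(phenylselanyl)tetrahydrofuran-2-carboxylate (aryl trans to ester, selenium trans to aryl) | COC(=O)[C@H]1OC(=O)[C@@H]([Se]c2ccccc2)[C@@H]1c1ccc(OCOC)c(OCOC)c1
F3 | step 6 | methyl (2S)-3-[3,4-bis(methoxymethoxy)phenyl]-5-oxo-2,5-dihydrofuran-2-carboxylate | COC(=O)[C@H]1OC(=O)C=C1c1ccc(OCOC)c(OCOC)c1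
F0 | step 7 | none | none
F4 | step 10 | [3,4-bis(methoxymethoxy)phenyl]zinc chloride | COCOc1ccc([Zn]Cl)cc1OCOC
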